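**Plan**

- Numbering of the decalin: C1 carries the ester, C2 the ring A methyl, C4a and C8a the angular methyls, and C5=C6 is the ring B alkene. The retrosynthesis cuts the glyceryl ester C–O bond, adds a helper ketone at C4, cuts C4a–C5 and C6–C7 together, then C8a–CH3, then ring A by Michael addition and aldol condensation.
- Forward: ring A is made first by an asymmetric Robinson annulation, and the quaternary C8a by conjugate methylation. Ring B is then closed onto ring A by union with a C8 alkenyl dihalide that already carries the side chain, C4 is deoxygenated, and the glycerol unit is attached last.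
- Feature that allows the event: C5=C6 lies between C4a, which becomes an enolate carbon once C4 is a ketone, and C7, the end of a two-carbon arm on C8a that can carry zinc. A (Z)-2-bromo-1-iodoalkene then links both carbons as a cis-alkene-1,2-diyl unit.
- Stereochemistry: the C2 methyl centre is set by the organocatalyst and C1 settles trans to it by equilibration. C8a is set by cuprate addition trans to the C2 methyl, and C4a by the cis ring closure that the tether enforces. The glycerol centre comes from (S)-glycidol.

Key step: step 8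

Remark on the chemistry: 1, 2, 9 and 18 are taken as commercial. The ester-bearing ring carbon is epimerisable in every intermediate and is drawn in its trans (thermodynamic) form; a cis portion would converge under the alkoxide of step 8.

**Step 1**
Reactants: 1 ethyl 5-(benzyloxy)-3-oxopentanoate; 2 (E)-pent-3-en-2-one
Product: 4 ethyl (1S,6R)-2-[2-(benzyloxy)ethyl]-6-methyl-4-oxocyclohex-2-ene-1-carboxylate, via Michael adduct 3 (not isolated)
Conditions: 9-amino-9-deoxy-epi-cinchona primary amine (cat., the pseudoenantiomer that gives 6R), PhCO2H (cat.), toluene, rt; then p-TsOH (cat.), toluene, reflux, Dean–Stark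
Reagents that add atoms: none
Why: Iminium activation of the enone by the chiral primary amine should direct the β-keto ester to one face of the β-carbon (organocatalytic asymmetric Michael addition) and set the methyl-bearing centre, after which acid drives the Robinson-type aldol condensation of the methyl ketone onto the keto ester carbonyl and lets C1 settle trans.

**Step 2**
Reactants: 4 ethyl (1S,6R)-2-[2-(benzyloxy)ethyl]-6-methyl-4-oxocyclohex-2-ene-1-carboxylate
Product: 6 ethyl (1S,2S,6R)-2-[2-(benzyloxy)ethyl]-2,3,6-trimethyl-4-oxocyclohexane-1-carboxylate (mixture at C3), via lithium enolate 5 (not isolated)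
Conditions: Me2CuLi (from CuI, MeLi), Et2O, −20 to 0 °C; then MeI, HMPA, THF, −30 °C to rt
Reagents that add atoms: lithium dimethylcuprate C[Cu-]C.[Li+]; iodomethane CI
Why: Tandem cuprate conjugate addition and enolate C-methylation; axial attack on the half-chair that keeps the C6 methyl equatorial should place the new methyl trans to it (the known preference of 5-substituted cyclohexenones) and so set the quaternary C2, while the C3 centre is erased again in step 8.

**Step 3**
Reactants: 6 ethyl (1S,2S,6R)-2-[2-(benzyloxy)ethyl]-2,3,6-trimethyl-4-oxocyclohexane-1-carboxylate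
Product: 7 ethyl (1S,2S,6R)-2-(2-hydroxyethyl)-2,3,6-trimethyl-4-oxocyclohexane-1-carboxylate
Conditions: H2 (1 atm), Pd/C, EtOAc, rt
Reagents that add atoms: none
Why: Hydrogenolysis of a benzyl ether; the molecule holds no alkene at this stage and ketone and ester are inert.

**Step 4**
Reactants: 7 ethyl (1S,2S,6R)-2-(2-hydroxyethyl)-2,3,6-trimethyl-4-oxocyclohexane-1-carboxylate
Product: 8 ethyl (1S,2S,6R)-2-(2-iodoethyl)-2,3,6-trimethyl-4-oxocyclohexane-1-carboxylate
Conditions: I2, PPh3, imidazole, CH2Cl2, 0 °C (crude 7 used at once)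
Reagents that add atoms: iodine II
Why: Appel-type iodination of a primary alcohol; immediate conversion keeps the hydroxy ester from lactonising.

**Step 5**
Reactants: 9 5-bromo-2-methylpent-2-ene
Product: 10 6-methylhept-5-en-1-yne
Conditions: lithium acetylide–ethylenediamine complex, DMSO, 0 °C to rt
Reagents that add atoms: lithium acetylide–ethylenediamine complex [Li+].[C-]#C.NCCN
Why: SN2 alkylation of an acetylide by a primary homoallylic bromide.

**Step 6**
Reactants: 10 6-methylhept-5-en-1-yne
Product: 11 1-iodo-6-methylhept-5-en-1-yne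
Conditions: N-iodosuccinimide, AgNO3 (cat.), acetone, rt
Reagents that add atoms: N-iodosuccinimide O=C1CCC(=O)N1I
Why: Silver-catalysed electrophilic iodination of a terminal alkyne, which leaves the trisubstituted alkene alone.

**Step 7**
Reactants: 11 1-iodo-6-methylhept-5-en-1-yne
Product: 12 (1Z)-2-bromo-1-iodo-6-methylhepta-1,5-diene
Conditions: LiBr, AcOH, Pd(OAc)2 (cat.), rt
Reagents that add atoms: lithium bromide [Li+].[Br-]
Why: Anti hydrobromination of a 1-iodoalkyne (trans-bromopalladation by divalent palladium, then protonolysis) should put bromine on the internal carbon and cis to iodine, which is the geometry the annulation needs.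

**Step 8**
Reactants: 8 ethyl (1S,2S,6R)-2-(2-iodoethyl)-2,3,6-trimethyl-4-oxocyclohexane-1-carboxylate; 12 (1Z)-2-bromo-1-iodo-6-methylhepta-1,5-diene
Product: 15 ethyl (1S,2R,4aR,8aR)-2,4a,8a-trimethyl-5-(4-methylpent-3-en-1-yl)-4-oxo-1,2,3,4,4a,7,8,8a-octahydronaphthalene-1-carboxylate, via alkylzinc iodide 13 (not isolated), via alkenyl bromide 14 (not isolated)
Conditions: Zn dust, LiCl, THF, 40 °C; then 12, Pd2(dba)3 (cat.), XPhos, rt; then NaOt-Bu, toluene, 70 °C (one pot)
Reagents that add atoms: none
Why: Zinc insertion into the C–I bond of 8 gives 13, which transmetalates to the alkenylpalladium formed by oxidative addition of zerovalent palladium into the weaker C–I bond of 12, and reductive elimination forms C6–C7 with retention of alkene geometry (Negishi sp3–sp2 coupling) to give 14. The same catalyst then inserts into the remaining alkenyl C–Br bond, alkoxide forms the ketone enolate reversibly, and reductive elimination from the alkenyl(enolate)palladium forms C4a–C5; the closest known type is the palladium-catalysed intramolecular α-alkenylation of a ketone. Ring B closes as a six-membered ring in the enolexo sense through a seven-membered palladacycle, and only the C4a enolate can reach the alkenyl carbon in a six-membered ring, so the regioisomeric enolate is funnelled back by proton exchange. The new quaternary centre C4a is set by the tether: the bond must form perpendicular to the enolate plane, which is possible only on the face that carries the C8a arm, so the fusion is cis and the two angular methyls end up syn. The step needs C–I to react before C–Br (secured by bond strength and the less hindered terminal position), a cis relation of the two halogens (both couplings are stereoretentive, so C4a and C7 sit cis on C5=C6), and no migration of the new alkene, which the quaternary C4a rules out.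

**Step 9**
Reactants: 15 ethyl (1S,2R,4aR,8aR)-2,4a,8a-trimethyl-5-(4-methylpent-3-en-1-yl)-4-oxo-1,2,3,4,4a,7,8,8a-octahydronaphthalene-1-carboxylate
Product: 17 (1S,2R,4aR,8aR)-2,4a,8a-trimethyl-5-(4-methylpent-3-en-1-yl)-1,2,3,4,4a,7,8,8a-octahydronaphthalene-1-carboxylic acid, via hydrazone 16 (not isolated)
Conditions: N2H4·H2O, KOH, diethylene glycol, 130 then 200 °C; then aq. HCl
Reagents that add atoms: potassium hydroxide [K+].[OH-]
Why: Wolff–Kishner reduction (Huang–Minlon procedure) removes the helper ketone and saponifies the ester in the same operation; the isolated alkenes are inert and C1 already holds its favoured equatorial configuration.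

**Step 10**
Reactants: 18 (S)-glycidol
Product: 19 (R)-glycidyl acetate [(2R)-oxiran-2-ylmethyl acetate]
Conditions: Ac2O, Et3N, DMAP (cat.), CH2Cl2, 0 °C
Reagents that add atoms: acetic anhydride CC(=O)OC(C)=O
Why: O-acetylation of a primary alcohol; the stereocentre is not touched and only its descriptor changes.

**Step 11**
Reactants: 17 (1S,2R,4aR,8aR)-2,4a,8a-trimethyl-5-(4-methylpent-3-en-1-yl)-1,2,3,4,4a,7,8,8a-octahydronaphthalene-1-carboxylic acid; 19 (R)-glycidyl acetate
Product: 20 (2S)-3-(acetyloxy)-2-hydroxypropyl (1S,2R,4aR,8aR)-2,4a,8a-trimethyl-5-(4-methylpent-3-en-1-yl)-1,2,3,4,4a,7,8,8a-octahydronaphthalene-1-carboxylate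
Conditions: (salen)Co(OTs) (cat., matched enantiomer), i-Pr2NEt, t-BuOMe, rt
Reagents that add atoms: none
Why: Ring opening of a terminal epoxide by a carboxylic acid under catalysis by a trivalent cobalt salen Lewis acid should occur at the CH2 terminus, so the glycerol centre is carried over unchanged and the secondary hydroxyl is set free directly.

**Compound list**

1 | ethyl 5-(benzyloxy)-3-oxopentanoate | CCOC(=O)CC(=O)CCOCc1ccccc1 | starting material
2 | (E)-pent-3-en-2-one | C/C=C/C(C)=O | starting material
3 | ethyl (3R)-2-[3-(benzyloxy)propanoyl]-3-methyl-5-oxohexanoate (Michael adduct) | CCOC(=O)C(C(=O)CCOCc1ccccc1)[C@H](C)CC(C)=O | intermediate (not isolated)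
4 | ethyl (1S,6R)-2-[2-(benzyloxy)ethyl]-6-methyl-4-oxocyclohex-2-ene-1-carboxylate | CCOC(=O)[C@H]1[C@H](C)CC(=O)C=C1CCOCc1ccccc1 | intermediate
5 | lithium enolate of ethyl (1S,2S,6R)-2-[2-(benzyloxy)ethyl]-2,6-dimethyl-4-oxocyclohexane-1-carboxylate (C3=C4 enolate) | CCOC(=O)[C@H]1[C@H](C)CC([O-])=C[C@]1(C)CCOCc1ccccc1.[Li+] | intermediate (not isolated)
6 | ethyl (1S,2S,6R)-2-[2-(benzyloxy)ethyl]-2,3,6-trimethyl-4-oxocyclohexane-1-carboxylate | CCOC(=O)[C@H]1[C@H](C)CC(=O)C(C)[C@]1(C)CCOCc1ccccc1 | intermediate
7 | ethyl (1S,2S,6R)-2-(2-hydroxyethyl)-2,3,6-trimethyl-4-oxocyclohexane-1-carboxylate | CCOC(=O)[C@H]1[C@H](C)CC(=O)C(C)[C@]1(C)CCO | intermediate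
8 | ethyl (1S,2S,6R)-2-(2-iodoethyl)-2,3,6-trimethyl-4-oxocyclohexane-1-carboxylate | CCOC(=O)[C@H]1[C@H](C)CC(=O)C(C)[C@]1(C)CCI | intermediate
9 | 5-bromo-2-methylpent-2-ene | CC(C)=CCCBr | starting material
10 | 6-methylhept-5-en-1-yne | C#CCCC=C(C)C | intermediate
11 | 1-iodo-6-methylhept-5-en-1-yne | IC#CCCC=C(C)C | intermediate
12 | (1Z)-2-bromo-1-iodo-6-methylhepta-1,5-diene | I/C=C(\Br)CCC=C(C)C | intermediate
13 | alkylzinc iodide from 8 (zinc in place of iodine) | CCOC(=O)[C@H]1[C@H](C)CC(=O)C(C)[C@]1(C)CC[Zn]I | intermediate (not isolated)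
14 | ethyl (1S,2S,6R)-2-[(3Z)-4-bromo-8-methylnona-3,7-dien-1-yl]-2,3,6-trimethyl-4-oxocyclohexane-1-carboxylate | CCOC(=O)[C@H]1[C@H](C)CC(=O)C(C)[C@]1(C)CC/C=C(\Br)CCC=C(C)C | intermediate (not isolated)
15 | ethyl (1S,2R,4aR,8aR)-2,4a,8a-trimethyl-5-(4-methylpent-3-en-1-yl)-4-oxo-1,2,3,4,4a,7,8,8a-octahydronaphthalene-1-carboxylate | CCOC(=O)[C@H]1[C@H](C)CC(=O)[C@]2(C)C(CCC=C(C)C)=CCC[C@]12C | intermediate
16 | C4 hydrazone of 15 | CCOC(=O)[C@H]1[C@H](C)CC(=NN)[C@]2(C)C(CCC=C(C)C)=CCC[C@]12C | intermediate (not isolated)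
17 | (1S,2R,4aR,8aR)-2,4a,8a-trimethyl-5-(4-methylpent-3-en-1-yl)-1,2,3,4,4a,7,8,8a-octahydronaphthalene-1-carboxylic acid | OC(=O)[C@H]1[C@H](C)CC[C@]2(C)C(CCC=C(C)C)=CCC[C@]12C | intermediate
18 | (S)-glycidol | OC[C@H]1CO1 | starting material
19 | (R)-glycidyl acetate | CC(=O)OC[C@H]1CO1 | intermediate
20 | (2S)-3-(acetyloxy)-2-hydroxypropyl (1S,2R,4aR,8aR)-2,4a,8a-trimethyl-5-(4-methylpent-3-en-1-yl)-1,2,3,4,4a,7,8,8a-octahydronaphthalene-1-carboxylate | CC(=O)OC[C@H](O)COC(=O)[C@H]1[C@H](C)CC[C@]2(C)C(CCC=C(C)C)=CCC[C@]12C | target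

**Count**

Total step count: 11. Longest linear sequence: 7 steps (1, 2, 3, 4, 8, 9, 11).

**Steps most likely to fail**

Step 8. The reductive elimination that joins the hindered alkenylpalladium to the fully substituted enolate carbon may be slow, so that protodebromination or β-hydride loss from the palladium enolate takes over. The fallback keeps the Negishi coupling but closes the ring with a radical. It sets out from 8 and 12: the coupling alone (Zn, LiCl; then Pd(PPh3)4, THF, rt) should give 14, which is isolated. TMSCl, NaI and Et3N in MeCN should then give the more substituted silyl enol ether, ethyl (1S,2R,6R)-2-[(3Z)-4-bromo-8-methylnona-3,7-dien-1-yl]-2,3,6-trimethyl-4-(trimethylsilyloxy)cyclohex-3-ene-1-carboxylate F1. Bu3SnH and AIBN in refluxing benzene generate the alkenyl radical, whose 6-exo attack on the methyl-bearing enol ether carbon should give the cis-fused silyl ether, ethyl (1S,2R,4aR,8aR)-2,4a,8a-trimethyl-5-(4-methylpent-3-en-1-yl)-4-(trimethylsilyloxy)-1,2,3,4,4a,7,8,8a-octahydronaphthalene-1-carboxylate F2. K2CO3 in MeOH frees the 4-hydroxy ester F3, and Dess–Martin periodinane brings the route back at 15.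

Step 2. Facial selectivity in the cuprate addition may be poor, because the ester at C1 and the methyl at C6 direct to opposite faces, and proton transfer within the enolate may precede methylation. The fallback replaces substrate control by catalyst control. It sets out from 4: Me3Al with Cu(O2CC4H3S) (monovalent copper thiophene-2-carboxylate) and the matched chiral phosphoramidite ligand in Et2O, followed by TMSOTf, should give the silyl enol ether, ethyl (1S,2S,6R)-2-[2-(benzyloxy)ethyl]-2,6-dimethyl-4-(trimethylsilyloxy)cyclohex-3-ene-1-carboxylate F4. Benzyltrimethylammonium fluoride and MeI in THF then methylate C3 regiospecifically and bring the route back at 6.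

Step 11. Acyl migration between the glycerol oxygens, or opening at the internal epoxide carbon, may occur. The fallback builds the glyceride through an acetonide. It sets out from 17: Mitsunobu esterification with (R)-solketal, [(4R)-2,2-dimethyl-1,3-dioxolan-4-yl]methanol (PPh3, DIAD, THF), should give [(4S)-2,2-dimethyl-1,3-dioxolan-4-yl]methyl (1S,2R,4aR,8aR)-2,4a,8a-trimethyl-5-(4-methylpent-3-en-1-yl)-1,2,3,4,4a,7,8,8a-octahydronaphthalene-1-carboxylate F5. Aqueous AcOH at rt removes the acetonide to give the (2S)-2,3-dihydroxypropyl ester F6, and AcCl with 2,4,6-collidine in CH2Cl2 at −78 °C acetylates the primary hydroxyl only, which brings the route back at 20.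

**Further compounds**

F1 | step 8 | ethyl (1S,2R,6R)-2-[(3Z)-4-bromo-8-methylnona-3,7-dien-1-yl]-2,3,6-trimethyl-4-(trimethylsilyloxy)cyclohex-3-ene-1-carboxylate | CCOC(=O)[C@H]1[C@H](C)CC(O[Si](C)(C)C)=C(C)[C@]1(C)CC/C=C(\Br)CCC=C(C)C
F2 | step 8 | ethyl (1S,2R,4aR,8aR)-2,4a,8a-trimethyl-5-(4-methylpent-3-en-1-yl)-4-(trimethylsilyloxy)-1,2,3,4,4a,7,8,8a-octahydronaphthalene-1-carboxylate (C4 epimers) | CCOC(=O)[C@H]1[C@H](C)CC(O[Si](C)(C)C)[C@]2(C)C(CCC=C(C)C)=CCC[C@]12C
F3 | step 8 | ethyl (1S,2R,4aR,8aR)-4-hydroxy-2,4a,8a-trimethyl-5-(4-methylpent-3-en-1-yl)-1,2,3,4,4a,7,8,8a-octahydronaphthalene-1-carboxylate (C4 epimers) | CCOC(=O)[C@H]1[C@H](C)CC(O)[C@]2(C)C(CCC=C(C)C)=CCC[C@]12C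
F4 | step 2 | ethyl (1S,2S,6R)-2-[2-(benzyloxy)ethyl]-2,6-dimethyl-4-(trimethylsilyloxy)cyclohex-3-ene-1-carboxylate | CCOC(=O)[C@H]1[C@H](C)CC(O[Si](C)(C)C)=C[C@]1(C)CCOCc1ccccc1
F5 | step 11 | [(4S)-2,2-dimethyl-1,3-dioxolan-4-yl]methyl (1S,2R,4aR,8aR)-2,4a,8a-trimethyl-5-(4-methylpent-3-en-1-yl)-1,2,3,4,4a,7,8,8a-octahydronaphthalene-1-carboxylate | CC1(C)OC[C@@H](COC(=O)[C@H]2[C@H](C)CC[C@]3(C)C(CCC=C(C)C)=CCC[C@]23C)O1
F6 | step 11 | (2S)-2,3-dihydroxypropyl (1S,2R,4aR,8aR)-2,4a,8a-trimethyl-5-(4-methylpent-3-en-1-yl)-1,2,3,4,4a,7,8,8a-octahydronaphthalene-1-carboxylate | OC[C@H](O)COC(=O)[C@H]1[C@H](C)CC[C@]2(C)C(CCC=C(C)C)=CCC[C@]12C
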